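## Analysis of the target

The target 15 is a single oxolane ring, numbered here O1, C2 (3,4,5-trimethoxyphenyl), C3 (CH2OH), C4 (3,4,5-trimethoxybenzoyl) and C5H2; the only other rings are the two arenes. Its three stereocentres are contiguous, (2S,3S,4R) in this numbering: the C2 aryl and the C3 hydroxymethyl group are cis, and the C4 aroyl group is trans to the hydroxymethyl group and so also trans to the aryl group. C4 is α to an aryl ketone and can be epimerised; because the aroyl group is trans to its neighbour at C3, the required configuration is the more stable one and can be left to equilibration. The cis relationship between C2 and C3 is the less stable one and cannot be corrected later, so C3 must be set kinetically relative to C2, and C2 is the only centre that needs an absolute source of chirality. Three sites are sensitive: the C2–O1 bond is a benzylic ether of an electron-rich arene, which acid can ionise with loss of the 2,3-cis relationship; O1–C5–C4–C=O is a β-alkoxy ketone, which strong base can open by E1cB; and the primary alcohol will attack any ester placed on C4. The difficulty is therefore to put three different carbon substituents on adjacent ring atoms, one pair of them in the less stable cis arrangement, without using acid. The plan rests on two features. O1–C5–C4(C=O) is the footprint of an alkoxide adding to an α-methylene ketone, and C3, bonded to the ketone α-carbon C4 and carrying a one-carbon branch, can be the internal carbon of a terminal alkyne whose terminal carbon becomes the CH2 of the hydroxymethyl group.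

## Retrosynthetic reasoning

15 ⇒ 14. The last bond cut is the O–Si bond of silyl ether 14. The hydroxymethyl group must stay masked until C4 has lost its ester, because a free CH2OH cis to an ester on C4 would close a γ-lactone. The forward step only has to remove silicon without exposing the β-alkoxy ketone to strong base.

14 ⇒ 12. A methoxycarbonyl group is added back to C4, giving β-keto ester 12. This ester is what makes C4 a soft carbon nucleophile in the ring-forming step. In the forward direction it is removed by dealkoxycarbonylation, and the C4–H centre then equilibrates (through mixture 13) to the aroyl-trans arrangement, so both C4 epimers of 12 converge on 14.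

12 ⇒ 11 ⇒ 9. The CH2O group and the hydrogen on C3 are traced back to the exocyclic alkene of 9. Hydroboration (through borane 10) must deliver hydrogen to C3 from the face away from the C2 aryl group, which pushes the new CH2 group to the aryl face and fixes the cis pair; oxidation and silylation give 12. This route to C3 is preferred because the alkene is a direct product of the ring closure and C2, next to it, is the stereocentre best placed to differentiate its faces.

9 ⇒ 4 + 7. The central disconnection cuts O1–C5 and C3–C4. Cutting here, and not at C2–C3 or C2–O1, leaves the C2 stereocentre untouched inside a simple carbinol (4) and lets both carbonyl groups of 7 activate the acceptor. One step then gives the ring, two skeletal bonds and the full carbon skeleton from two fragments of similar size. The forward reaction (through adduct 8) has to make alkoxide addition outrun polymerisation of 7 and close the ring through carbon in the 5-exo mode.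

4 ⇒ 3 ⇒ 1 + 2. The carbinol carbon–alkyne bond is cut to aldehyde 1 and acetylide 2, and the S enantiomer is taken from racemate 3 by enzymatic resolution. Enantioselective reduction at the ketone oxidation level was set aside, because a carbonyl flanked by an aryl and an alkynyl group offers a catalyst two unsaturated substituents of similar demand. An acylating enzyme separates aryl from ethynyl cleanly.

7 ⇒ 6 ⇒ 1 + 5. The bond between the ketone carbon and the acrylate α-carbon is cut to aldehyde 1 and acrylate 5 (Morita–Baylis–Hillman coupling to 6, then oxidation). An aminomethylation–elimination sequence on a β-keto ester was set aside because it liberates a secondary amine, which is a competing conjugate donor and a copper ligand, and because it consumes stoichiometric base; neither fits a catalytic alkoxide cycle. Both fragments therefore come from 1.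

## Alternatives that were turned down

Alternative 1: Prins–pinacol route to the all-cis aldehyde A1. The disconnection cuts C2–C3 and C4–C5. In the forward direction SnCl4 would ionise an aryl acetal to an oxocarbenium ion, a Z-alkene would close C2–C3 through a chair, and a 1,2-shift of a ring carbon would form C4–C5 and leave a formyl group on C4. In its favour, the ring and two C–C bonds form in one step, and the 2,3-cis relationship follows from alkene geometry inside the ring-forming transition state. On that point it is stronger than the chosen route, which relies on reagent approach to an exocyclic alkene. Against it for this target: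
- C4 of A1 carries hydrogen, so the alkene carbon that becomes C4 would bear the positive charge as an unstabilised secondary cation. Cascades of this kind depend on tertiary or heteroatom-stabilised cations.
- SnCl4 can re-ionise the electron-rich benzylic C2–O1 bond of the product and scramble C2.
- A1 has a formyl group where the aroyl group is needed, so aryl-metal addition, oxidation, C4 inversion from cis to trans and desilylation would follow.
- The absolute configuration would have to come from an enantiopure Z-alkenyl diol, itself several steps away.

The chosen strategy brings the aroyl group in from the start and uses no Lewis acid, at the price of setting C3 in a separate step.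

Alternative 2: semipinacol ring contraction to A2, the tert-butyldimethylsilyl ether of 15. The disconnection cuts C3–C4. In the forward direction KOtBu would deprotonate a tertiary aryl carbinol on a tetrahydropyran, and ring carbon C3 would migrate to the neighbouring mesylate-bearing carbon with inversion, expelling mesylate and leaving the aroyl group on the contracted ring. In its favour, the shift is stereospecific, all oxidation states are final, and A2 is one deprotection from 15. In end-game brevity and in fidelity at C4 it is stronger than the chosen route. Against it:
- The substrate of the shift needs four defined centres on a pyran, including a tertiary carbinol and an equatorial mesylate antiperiplanar to the migrating ring bond, so the linear sequence before the key step is long.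
- Epoxide closure, aryl migration and elimination compete with the ring-bond shift.
- Stoichiometric KOtBu meets a β-alkoxy ketone product.
- The fidelity at C4 buys little, because that centre equilibrates to the required trans arrangement anyway.

The chosen strategy reaches the same ring convergently in one step from two short fragments and leaves C4 to thermodynamics.

Alternative 3: carbene-catalysed homoenolate annulation to the cis lactone A3. The disconnection cuts C2–C3 and the lactone O–C(=O) bond, leading to aldehyde 1 and the enal A4. In the forward direction a chiral triazolium-derived carbene would turn A4 into a homoenolate, whose β-carbon adds to 1; the new alkoxide then captures the acyl azolium. In its favour, C2 and C3, the difficult cis pair, would both be set in one catalytic asymmetric C–C bond formation with no resolution. That is stronger than the chosen route, which discards half of a racemate and sets C3 by substrate control. Against it: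
- Aldehyde 1 is electron-rich and a poor electrophile, so self-reaction or protonation of the homoenolate competes.
- Diastereo- and enantioselectivity of such intermolecular annulations depend strongly on the substrate.
- A4 carries a γ-leaving group that can be expelled at the acyl-anion stage.
- A3 lacks the aroyl group and has C5 as a lactone carbonyl. It needs α-aroylation and then reduction of the lactone C=O to CH2 beside a ketone, usually by silane and Lewis acid, which endangers the C2–O1 bond.

The chosen strategy has C5 as CH2 and the aroyl group in place from the ring-forming step onward.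

Key step: step 5

Remark on the chemistry: every compound is cited by the oxolane numbering of the target (O1, C2 aryl, C3, C4 aroyl, C5H2), also where systematic nomenclature would number differently. Compounds 9 to 13 are handled as mixtures of C4 epimers.

Step 1
Reactants: 1 3,4,5-trimethoxybenzaldehyde; 2 ethynylmagnesium bromide
Product: 3 rac-1-(3,4,5-trimethoxyphenyl)prop-2-yn-1-ol
Conditions: HC≡CMgBr (0.5 M in THF), THF, 0 °C → rt; aq. NH4Cl
Reagents that add atoms: none
Why: Grignard 1,2-addition of the acetylide to a non-enolisable aromatic aldehyde; the carbinol forms racemic and is resolved in step 2.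

Step 2
Reactants: 3 rac-1-(3,4,5-trimethoxyphenyl)prop-2-yn-1-ol
Product: 4 (1S)-1-(3,4,5-trimethoxyphenyl)prop-2-yn-1-ol
Conditions: Novozym 435 (immobilised Candida antarctica lipase B), vinyl acetate, MTBE, 30 °C, stopped just past half conversion; chromatography
Reagents that add atoms: none
Why: Lipase-catalysed kinetic resolution by irreversible transesterification; the enzyme should acylate the enantiomer that fits the large aryl group and the slim ethynyl group into its large and medium pockets, the (R)-carbinol, so that (S)-4 remains as the free alcohol, its assignment to be checked by chiral HPLC against 3.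

Step 3
Reactants: 1 3,4,5-trimethoxybenzaldehyde; 5 methyl acrylate
Product: 6 methyl 2-[hydroxy(3,4,5-trimethoxyphenyl)methyl]prop-2-enoate (racemic)
Conditions: DABCO, MeOH, rt, prolonged
Reagents that add atoms: none
Why: Morita–Baylis–Hillman reaction; the electron-rich aldehyde should react slowly but cleanly, and the racemic carbinol centre is removed by oxidation in step 4.

Step 4
Reactants: 6 methyl 2-[hydroxy(3,4,5-trimethoxyphenyl)methyl]prop-2-enoate
Product: 7 methyl 2-(3,4,5-trimethoxybenzoyl)prop-2-enoate
Conditions: Dess–Martin periodinane, CH2Cl2, 0 °C → rt; filtration through basic alumina; solution used at once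
Reagents that add atoms: none
Why: Dess–Martin oxidation of the benzylic, allylic carbinol under base-free, non-nucleophilic conditions that leave the doubly activated alkene alone; 7 is not stored because 2-acyl acrylates dimerise by hetero-Diels–Alder reaction and polymerise.

Step 5
Reactants: 4 (1S)-1-(3,4,5-trimethoxyphenyl)prop-2-yn-1-ol; 7 methyl 2-(3,4,5-trimethoxybenzoyl)prop-2-enoate
Product: 9 methyl (2R)-3-methylidene-4-(3,4,5-trimethoxybenzoyl)-2-(3,4,5-trimethoxyphenyl)oxolane-4-carboxylate (both C4 epimers), via oxa-Michael keto ester adduct 8 (not isolated)
Conditions: KOtBu (0.2 equiv), CuI (0.1 equiv), THF, rt, argon; 7 added slowly by syringe pump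
Reagents that add atoms: none
Why: KOtBu converts 4 into its alkoxide, which adds to the unsubstituted β-carbon of 7 (oxa-Michael addition, bond O1–C5) and gives the stabilised keto ester enolate of 8. CuI binds the terminal alkyne and the enolate carbon adds to the internal alkyne carbon (bond C3–C4, Conia-ene-type carbometalation); protonolysis of the alkenylcopper by a further molecule of 4 releases 9 and returns alkoxide and monovalent copper, so both promoters are catalytic. The closest known reaction type is the alkoxide- and CuI-catalysed tandem oxa-Michael addition and carbocyclisation of propargylic alcohols with alkylidene malonates and related alkylidene 1,3-dicarbonyl acceptors, which gives 3-methylene oxolanes. The oxolane closes in the 5-exo-dig mode; 6-endo-dig attack is disfavoured because the terminal carbon is the metalated one and the three-atom tether C5–O1–C2 aligns the enolate with the internal carbon. C2 is not a new centre: no bond to it is made or broken, so its configuration is that of 4, and the descriptor reads R in 9 only because C3 now outranks the aryl group. The new quaternary centre C4 forms without useful control and 9 is carried on as both epimers, which is acceptable because C4 is reset in step 8. The step needs carbon and not oxygen attack of the ambident enolate (oxygen attack would need a seven-membered ring), alkoxide addition faster than oligomerisation of 7 (slow addition keeps 7 dilute while ring closure is unimolecular), and a configurationally stable propargylic C–H (the base rests on the weakly basic enolate).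

Step 6
Reactants: 9 methyl (2R)-3-methylidene-4-(3,4,5-trimethoxybenzoyl)-2-(3,4,5-trimethoxyphenyl)oxolane-4-carboxylate
Product: 11 methyl (2S,3S)-3-(hydroxymethyl)-4-(3,4,5-trimethoxybenzoyl)-2-(3,4,5-trimethoxyphenyl)oxolane-4-carboxylate (both C4 epimers), via B-alkyl-9-BBN adduct 10 (not isolated)
Conditions: 9-BBN, THF, 0 °C → rt; then aq. NaOAc, 30% H2O2, 0 °C
Reagents that add atoms: hydrogen peroxide, OO
Why: Hydroboration–oxidation; boron goes to the terminal carbon and hydrogen to C3 from the face opposite the C2 aryl group, so the CH2OH group ends cis to the aryl group (3S), and the C–B bond is oxidised with retention. The aryl ketone is deactivated by three methoxy groups and shielded by the quaternary C4, so the bulky dialkylborane should reduce it more slowly than it adds to the alkene; the acetate-buffered peroxide avoids hydroxide, which would cleave the non-enolisable β-keto ester.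

Step 7
Reactants: 11 methyl (2S,3S)-3-(hydroxymethyl)-4-(3,4,5-trimethoxybenzoyl)-2-(3,4,5-trimethoxyphenyl)oxolane-4-carboxylate
Product: 12 methyl (2S,3S)-4-(3,4,5-trimethoxybenzoyl)-2-(3,4,5-trimethoxyphenyl)-3-{[(triisopropylsilyl)oxy]methyl}oxolane-4-carboxylate (both C4 epimers)
Conditions: TIPSOTf, 2,6-lutidine, CH2Cl2, −78 → 0 °C
Reagents that add atoms: triisopropylsilyl trifluoromethanesulfonate, CC(C)[Si](OS(=O)(=O)C(F)(F)F)(C(C)C)C(C)C
Why: Silylation of the primary alcohol with a silyl triflate and a hindered base is fast at low temperature, so the alcohol should be capped before the epimer with CH2OH cis to the ester can lactonise; the triisopropylsilyl ether should withstand chloride in hot wet DMSO.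

Step 8
Reactants: 12 methyl (2S,3S)-4-(3,4,5-trimethoxybenzoyl)-2-(3,4,5-trimethoxyphenyl)-3-{[(triisopropylsilyl)oxy]methyl}oxolane-4-carboxylate
Product: 14 (3,4,5-trimethoxyphenyl)[(2S,3S,4R)-2-(3,4,5-trimethoxyphenyl)-3-{[(triisopropylsilyl)oxy]methyl}oxolan-4-yl]methanone, via C4-epimeric ketone mixture 13 (not isolated)
Conditions: LiCl, DMSO, H2O, 140 °C; then DBU (cat.), rt
Reagents that add atoms: none
Why: Krapcho dealkoxycarbonylation: chloride demethylates the ester by SN2, the β-keto carboxylate loses CO2 and water protonates the ketone enolate. The C4–H centre, α to the aryl ketone, then equilibrates under DBU to the epimer with the aroyl group trans to the bulky C3 substituent (4R, thermodynamic control), so both C4 epimers of 12 converge.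

Step 9
Reactants: 14 (3,4,5-trimethoxyphenyl)[(2S,3S,4R)-2-(3,4,5-trimethoxyphenyl)-3-{[(triisopropylsilyl)oxy]methyl}oxolan-4-yl]methanone
Product: 15 (3,4,5-trimethoxyphenyl)[(2S,3S,4R)-3-(hydroxymethyl)-2-(3,4,5-trimethoxyphenyl)oxolan-4-yl]methanone (systematic name [(3R,4S,5S)-4-(hydroxymethyl)-5-(3,4,5-trimethoxyphenyl)oxolan-3-yl](3,4,5-trimethoxyphenyl)methanone)
Conditions: TBAF, AcOH, THF, 0 °C → rt
Reagents that add atoms: none
Why: Fluoride-induced Si–O cleavage; acetic acid buffers the fluoride so that the β-alkoxy ketone is not exposed to strong base and the thermodynamic C4 configuration is left as it is.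

## Compound list

1 | 3,4,5-trimethoxybenzaldehyde | COc1cc(C=O)cc(OC)c1OC | starting material
2 | ethynylmagnesium bromide | C#C[Mg]Br | starting material
3 | rac-1-(3,4,5-trimethoxyphenyl)prop-2-yn-1-ol | OC(C#C)c1cc(OC)c(OC)c(OC)c1 | intermediate
4 | (1S)-1-(3,4,5-trimethoxyphenyl)prop-2-yn-1-ol | O[C@H](c1cc(OC)c(OC)c(OC)c1)C#C | intermediate
5 | methyl acrylate | C=CC(=O)OC | starting material
6 | methyl 2-[hydroxy(3,4,5-trimethoxyphenyl)methyl]prop-2-enoate, racemic | C=C(C(=O)OC)C(O)c1cc(OC)c(OC)c(OC)c1 | intermediate
7 | methyl 2-(3,4,5-trimethoxybenzoyl)prop-2-enoate | C=C(C(=O)OC)C(=O)c1cc(OC)c(OC)c(OC)c1 | intermediate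
8 | methyl 3-oxo-2-({[(1S)-1-(3,4,5-trimethoxyphenyl)prop-2-yn-1-yl]oxy}methyl)-3-(3,4,5-trimethoxyphenyl)propanoate, α-carbon unassigned, present as its enolate | COC(=O)C(CO[C@H](c1cc(OC)c(OC)c(OC)c1)C#C)C(=O)c1cc(OC)c(OC)c(OC)c1 | intermediate (not isolated)
9 | methyl (2R)-3-methylidene-4-(3,4,5-trimethoxybenzoyl)-2-(3,4,5-trimethoxyphenyl)oxolane-4-carboxylate, both C4 epimers, C2 configured as in 4 | COC(=O)C1(C(=O)c2cc(OC)c(OC)c(OC)c2)CO[C@H](c2cc(OC)c(OC)c(OC)c2)C1=C | intermediate
10 | B-alkyl-9-BBN adduct of 9: hydrogen on C3 trans to the C2 aryl group, 9-borabicyclo[3.3.1]nonan-9-yl on the former methylidene carbon, both C4 epimers | COC(=O)C1(C(=O)c2cc(OC)c(OC)c(OC)c2)CO[C@H](c2cc(OC)c(OC)c(OC)c2)[C@@H]1CB1C2CCCC1CCC2 | intermediate (not isolated)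
11 | methyl (2S,3S)-3-(hydroxymethyl)-4-(3,4,5-trimethoxybenzoyl)-2-(3,4,5-trimethoxyphenyl)oxolane-4-carboxylate, both C4 epimers | COC(=O)C1(C(=O)c2cc(OC)c(OC)c(OC)c2)CO[C@H](c2cc(OC)c(OC)c(OC)c2)[C@@H]1CO | intermediate
12 | methyl (2S,3S)-4-(3,4,5-trimethoxybenzoyl)-2-(3,4,5-trimethoxyphenyl)-3-{[(triisopropylsilyl)oxy]methyl}oxolane-4-carboxylate, both C4 epimers | COC(=O)C1(C(=O)c2cc(OC)c(OC)c(OC)c2)CO[C@H](c2cc(OC)c(OC)c(OC)c2)[C@@H]1CO[Si](C(C)C)(C(C)C)C(C)C | intermediate
13 | (3,4,5-trimethoxyphenyl)[(2S,3S)-2-(3,4,5-trimethoxyphenyl)-3-{[(triisopropylsilyl)oxy]methyl}oxolan-4-yl]methanone, mixture of C4 epimers | COc1cc(C(=O)C2CO[C@H](c3cc(OC)c(OC)c(OC)c3)[C@@H]2CO[Si](C(C)C)(C(C)C)C(C)C)cc(OC)c1OC | intermediate (not isolated)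
14 | (3,4,5-trimethoxyphenyl)[(2S,3S,4R)-2-(3,4,5-trimethoxyphenyl)-3-{[(triisopropylsilyl)oxy]methyl}oxolan-4-yl]methanone | COc1cc(C(=O)[C@H]2CO[C@H](c3cc(OC)c(OC)c(OC)c3)[C@@H]2CO[Si](C(C)C)(C(C)C)C(C)C)cc(OC)c1OC | intermediate
15 | (3,4,5-trimethoxyphenyl)[(2S,3S,4R)-3-(hydroxymethyl)-2-(3,4,5-trimethoxyphenyl)oxolan-4-yl]methanone | COc1cc(C(=O)[C@H]2CO[C@H](c3cc(OC)c(OC)c(OC)c3)[C@@H]2CO)cc(OC)c1OC | target

## Step count and risk

Total step count: 9. Longest linear sequence: 7 steps (steps 1, 2, 5, 6, 7, 8, 9 from 1; the branch through steps 3 and 4 is equally long).

Least certain steps: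

Step 5 (key step). The most likely failure is anionic oligomerisation of 7, started by the alkoxide or by the enolate of 8, outrunning the copper-mediated ring closure. The keto ester enolate is a more stabilised and slower carbon nucleophile than a malonate enolate, so cyclisation may lag behind conjugate addition to a second molecule of 7. A lesser concern is erosion of configuration at the propargylic carbon by base-mediated propargyl–allenyl proton shift. The fallback sets out from 4 and 7 and separates the two bond formations. The potassium alkoxide of 4 is made stoichiometrically (KHMDS, THF, −78 °C), 7 is added at −78 °C and the mixture is quenched with AcOH to isolate 8. Neutral 8 is then cycloisomerised through its enol under π-acid catalysis (Ph3PAuCl/AgOTf, CH2Cl2, rt; Conia-ene reaction catalysed by monovalent gold, 5-exo-dig). The fallback returns to the route at 9 and makes no compound outside the list (F0).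

Step 6. The most likely failure is loss of chemoselectivity: the hindered alkene reacts slowly, and reduction of the aryl ketone by the borane then competes. Facial discrimination may also be weaker in the C4 epimer whose aroyl group lies on the face opposite the C2 aryl group. The fallback sets out from 9 and makes the over-reduction deliberate. Excess 9-BBN at 50 °C followed by the same buffered oxidation should give the diol methyl (2S,3S)-3-(hydroxymethyl)-4-[hydroxy(3,4,5-trimethoxyphenyl)methyl]-2-(3,4,5-trimethoxyphenyl)oxolane-4-carboxylate F1. One equivalent of TIPSOTf with 2,6-lutidine at −78 °C should silylate only the primary alcohol, giving the mono(triisopropylsilyl) ether of the diol F2. Dess–Martin oxidation of the hindered benzylic carbinol then returns to the route at 12.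

Step 8. The most likely failure is ring opening at 140 °C: the ketone enolate formed after loss of CO2 can expel O1 from C5 (retro-oxa-Michael), and chloride in wet DMSO can remove the silyl group early. The fallback sets out from 12 and replaces the halide SN2 pathway by neutral acyl–oxygen hydrolysis. Me3SnOH in 1,2-dichloroethane at 80 °C should give, after mild acidic work-up, the keto acid (2S,3S)-4-(3,4,5-trimethoxybenzoyl)-2-(3,4,5-trimethoxyphenyl)-3-{[(triisopropylsilyl)oxy]methyl}oxolane-4-carboxylic acid F5. Warming F5 in toluene at 60–80 °C should cause decarboxylation through the cyclic enol pathway to mixture 13, and catalytic DBU returns to the route at 14.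

Step 7. The most likely failure is lactonisation, during the oxidative work-up of step 6 or before silylation is complete, of the C4 epimer of 11 whose ester is cis to CH2OH. A lactone cannot go through step 8, because chloride would attack its O–CH2 carbon. The fallback sets out from 11. Lactonisation of that epimer is completed with catalytic DBU to give the cis-fused keto lactone 6a-(3,4,5-trimethoxybenzoyl)-4-(3,4,5-trimethoxyphenyl)tetrahydro-1H,3H-furo[3,4-c]furan-1-one F3 (aryl and lactone CH2 cis, as in 11), which is separated from the silylated other epimer. F3 is opened with LiOH in THF/H2O at 0 °C, and the solution is brought to pH 4–5 and warmed. The resulting (2S,3S)-3-(hydroxymethyl)-4-(3,4,5-trimethoxybenzoyl)-2-(3,4,5-trimethoxyphenyl)oxolane-4-carboxylic acid F4 should lose CO2 (hydrolytic decarboxylative opening of an α-acyl γ-butyrolactone). Equilibration of C4 with catalytic DBU then returns to the route at 15.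

## Further compounds

F0 | step 5 | none | none
F1 | step 6 | methyl (2S,3S)-3-(hydroxymethyl)-4-[hydroxy(3,4,5-trimethoxyphenyl)methyl]-2-(3,4,5-trimethoxyphenyl)oxolane-4-carboxylate, mixture at C4 and at the carbinol carbon | COC(=O)C1(C(O)c2cc(OC)c(OC)c(OC)c2)CO[C@H](c2cc(OC)c(OC)c(OC)c2)[C@@H]1CO
F2 | step 6 | methyl (2S,3S)-4-[hydroxy(3,4,5-trimethoxyphenyl)methyl]-2-(3,4,5-trimethoxyphenyl)-3-{[(triisopropylsilyl)oxy]methyl}oxolane-4-carboxylate, mixture at C4 and at the carbinol carbon | COC(=O)C1(C(O)c2cc(OC)c(OC)c(OC)c2)CO[C@H](c2cc(OC)c(OC)c(OC)c2)[C@@H]1CO[Si](C(C)C)(C(C)C)C(C)C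
F3 | step 7 | cis-fused 6a-(3,4,5-trimethoxybenzoyl)-4-(3,4,5-trimethoxyphenyl)tetrahydro-1H,3H-furo[3,4-c]furan-1-one, aryl cis to the lactone CH2 | O=C1OC[C@H]2[C@@H](c3cc(OC)c(OC)c(OC)c3)OC[C@@]12C(=O)c1cc(OC)c(OC)c(OC)c1
F4 | step 7 | (2S,3S)-3-(hydroxymethyl)-4-(3,4,5-trimethoxybenzoyl)-2-(3,4,5-trimethoxyphenyl)oxolane-4-carboxylic acid, carboxyl cis to CH2OH | OC(=O)[C@]1(C(=O)c2cc(OC)c(OC)c(OC)c2)CO[C@H](c2cc(OC)c(OC)c(OC)c2)[C@@H]1CO
F5 | step 8 | (2S,3S)-4-(3,4,5-trimethoxybenzoyl)-2-(3,4,5-trimethoxyphenyl)-3-{[(triisopropylsilyl)oxy]methyl}oxolane-4-carboxylic acid, both C4 epimers | OC(=O)C1(C(=O)c2cc(OC)c(OC)c(OC)c2)CO[C@H](c2cc(OC)c(OC)c(OC)c2)[C@@H]1CO[Si](C(C)C)(C(C)C)C(C)C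
A1 | alternative 1 | all-cis 3-[(tert-butyldiphenylsilyloxy)methyl]-2-(3,4,5-trimethoxyphenyl)oxolane-4-carbaldehyde | O=C[C@@H]1CO[C@H](c2cc(OC)c(OC)c(OC)c2)[C@@H]1CO[Si](c1ccccc1)(c1ccccc1)C(C)(C)C
A2 | alternative 2 | O-tert-butyldimethylsilyl ether of 15 | O=C(c1cc(OC)c(OC)c(OC)c1)[C@H]1CO[C@H](c2cc(OC)c(OC)c(OC)c2)[C@@H]1CO[Si](C)(C)C(C)(C)C
A3 | alternative 3 | cis-4-[(tert-butyldimethylsilyloxy)methyl]-5-(3,4,5-trimethoxyphenyl)oxolan-2-one | C1C(=O)O[C@H](c2cc(OC)c(OC)c(OC)c2)[C@@H]1CO[Si](C)(C)C(C)(C)C
A4 | alternative 3 | (E)-4-[(tert-butyldimethylsilyl)oxy]but-2-enal | O=C/C=C/CO[Si](C)(C)C(C)(C)C
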